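# The target: route proposal built on a transannular epoxy-acid lactonisation

Numbering throughout is that of the cembrane skeleton: C1 carries the acrylate carbons C15 (α-carbon), C16 (carboxyl) and C17 (methylene); C3 is the carbinol; C11 bears the acetate; C12 bears methyl C20 and the lactone oxygen; methyls C18 and C19 sit on C4 and C8.

## Analysis of the target

The target is a cembranoid. Its fourteen-membered carbocycle (C1–C14) is bridged by a seven-membered α-methylene lactone (C15, C16, O, C12, C13, C14, C1), so C1 and C12 are the fusion atoms. The macrocycle holds a skipped diene, 4E and 7E, both olefins trisubstituted, with the doubly allylic C6 between them. There are four stereocentres: 1R, 3S, 11S and 12R. C11 and C12 are adjacent and C1 and C3 are 1,3-related, but the two pairs are joined only through C13–C14 and the lactone, so in an open chain neither pair can direct the other. The sensitive groups are the exo-methylene lactone (a Michael acceptor), the allylic C3 alcohol, the acetate next to a tertiary ester, and the skipped diene, which can move into conjugation or take part in transannular cation–olefin reactions. The hard points are the ester bond to the fully substituted C12, the closure of a fourteen-membered ring with two E-trisubstituted olefins, and independent control of remote stereocentres. The plan rests on one feature: O11 and O12 are arranged as in an E-11,12-epoxide opened at C12 with inversion, and the C16 carboxyl lies five bonds from C12 (C16–C15–C1–C14–C13–C12). One transannular epoxide opening can therefore give the lactone ring, the C12 configuration and the free C11 hydroxyl together.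

## Retrosynthetic reasoning

**30 from 28 via 29.** The last two operations only change functional groups. The acetate can go on only once the C11 hydroxyl exists. The C3 silyl ether keeps O3 silent during lactone formation and is removed last with buffered fluoride, so the exo-methylene lactone never meets base.

**28 from 27.** The C12–O bond of the lactone is cut. This bond is the hardest to make by acylation (tertiary alcohol, medium ring). Cut as carboxylic acid plus epoxide, it becomes an asset: forward, the C16 acid of 27 opens the (11S,12S)-epoxide at C12 with inversion, which closes the seven-membered ring, sets 12R and frees the C11 hydroxyl. The forward reaction must choose C12 over C11 and stay stereospecific.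

**27 from 23, via 24 and with 25.** The C15=C17 bond is cut. The acrylic acid comes from malonic acid 24 by decarboxylative methylenation with 25, and 24 from diester 23. A malonate carries C15 and C16 safely through ring closure and redox steps, where an acrylate would be exposed to nucleophiles and hydrides for many steps.

**23 from 20, via 22 and 21.** C3 is corrected after ring closure: silyl ether 23 from carbinol 22, 22 from enone 21 by catalyst-controlled reduction, 21 by oxidation of 20. Two steps are spent so that the C3 configuration depends on the choice of catalyst and not on the conformation of the ring-closing transition state.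

**20 from 19.** The ring is opened at C3–C4, between the carbinol carbon and the trisubstituted olefin. Forward, an alkenyl iodide adds to an aldehyde (Nozaki–Hiyama–Kishi). The C4=C5 geometry is fixed beforehand in the iodide, and the reaction tolerates the epoxide and esters. The C3 aldehyde is exactly what the C1-setting step leaves behind, so no protecting group is needed between the two steps.

**19 from 17 and 18; 17 from 15 and 16.** C1–C15 is cut. Malonate 18 adds to enal 17 under iminium catalysis, which sets C1 by catalyst control, independent of the distant epoxide, and releases the C3 aldehyde. Enal 17 comes from aldehyde 15 by two-carbon Wittig homologation with 16 (C2 and C3).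

**15 from 12 via 14; 12 from 10 and 11.** The alkenyl iodide is traced to 2-alkyne 12; syn hydrozirconation and iodination put iodine on C4 with E geometry. Alkyne 12 comes from allylic bromide 10 and propyne 11 (C5–C6 bond; 11 supplies C4, C5 and C18). Joining an allylic electrophile to an alkyne avoids any olefination at C4=C5.

**10 from 6, via 8 and 7.** The epoxide is put on 6 by ketone-catalysed asymmetric epoxidation while C6 still carries the acetate. That ester makes C7=C8 electron-poor, so C11=C12 is the only olefin that reacts. The distinction is lost once C6 is alkylated, so the epoxidation must come first, and every later step is chosen to tolerate a trisubstituted epoxide.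

**6 from 1, via 2–5.** Farnesol 1 already holds C6–C14 and C1 with methyls C19 and C20 and both E olefins. Only the terminal isopropylidene is cut away (bromohydrin, epoxide, glycol cleavage) to expose C1 as an aldehyde, kept as acetal 6 until the alkenyl iodide is in place. All other carbons come from 11, 16, 18 and 25.

## Alternatives that were turned down

**Alternative 1:** Ring-closing alkyne metathesis at C4–C5, then introduction of C18.
- **Disconnection and key step.** The ring is opened at a C4≡C5 triple bond. The diyne A1 already carries the lactone, the 11-acetate and a C3 triethylsilyl ether, with methyl-capped alkynes at C3 and C6. Mo(≡CC6H4OMe)(OSiPh3)3 would close it to the cycloalkyne A2, and trans-hydrostannation with C-methylation at C4 would then build the E olefin.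
- **For.** Alkyne metathesis has no E/Z question at ring closure, tolerates esters and silyl ethers, and fixes the C4=C5 geometry afterwards by a stereodefined trans addition.
- **Against.** The lactone must exist in A1, so the tertiary C12–O bond has to be made on an open chain without the help of the ring. C3 must be set as a propargylic carbinol. The methyl group arrives only after cyclisation, through tin chemistry that needs a free C3 hydroxyl for regiocontrol, in the presence of the exo-methylene lactone. The doubly activated C6 methylene between alkyne and olefin is prone to isomerisation.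
- **Comparison.** This alternative is stronger on ring-closure reliability and on C4=C5 geometry. The chosen route offers instead a stereospecific C12–O bond and no carbon–carbon bond formation after cyclisation.

**Alternative 2:** Acylketene macrolactonisation and Carroll ring contraction at C1–C2.
- **Disconnection and key step.** C1–C2 is cut. The dioxinone alcohol A3 carries a masked acylketene at C2/C3 and an α,β-unsaturated seven-membered lactone with a hydroxymethyl group (C17) on C15. On heating, the C17 hydroxyl would be acylated to a large-ring β-keto ester; [3,3] rearrangement and decarboxylation would then form C1–C2, the C15=C17 methylene and the fourteen-membered ring, giving the 3-oxo compound A4.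
- **For.** One reagent-free operation makes a C–C bond, the methylene and the ring, and C3 needs no protecting group. This is the most step-economic ring formation of the four.
- **Against.** C1 is created in a macrocyclic sigmatropic transition state with only the remote C11/C12 centres to direct it. The rearrangement needs strong heating in the presence of a skipped diene and an acetate. The unsaturated lactone of A3 again requires the tertiary C12–O bond to be made on an open chain. Ketone A4 must be reduced diastereoselectively at C3 next to an exo-methylene lactone that is itself prone to conjugate reduction.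
- **Comparison.** This alternative is stronger on step count at the ring-forming stage. The chosen route offers catalyst control of C1 and C3 before the sensitive lactone exists.

**Alternative 3:** Allyl–alkenyl Stille macrocyclisation at C5–C6.
- **Disconnection and key step.** C5–C6 is cut. A5 carries a C5 alkenylstannane and a C6 allylic chloride on a chain that already holds the lactone, the acetate and the C3 silyl ether. Pd2(dba)3 with AsPh3 would couple the two ends to give A6, which is identical with 29.
- **For.** All four stereocentres and the C4=C5 geometry are fixed before ring closure, the coupling is neutral, and the product is one step from the target.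
- **Against.** The π-allyl intermediate can lose the C7=C8 geometry by syn/anti exchange, can eliminate to a diene, and zerovalent palladium can pull the skipped diene into conjugation. A5 is long to make, because the stannane, the chloride and the exo-methylene lactone must coexist. The tertiary lactone is again built without the ring.
- **Comparison.** This alternative is stronger in needing no correction at C3 after cyclisation. The chosen route offers the C12–O bond made with stereochemical control inside the preformed ring, and avoids tin.

Key step: step 20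

Assumption: the facial sense of the ketone-catalysed epoxidation (step 6), the prolinol-catalysed Michael addition (step 13) and the oxazaborolidine reduction (step 16) is taken from the accepted transition-state models; if one proved opposite, the enantiomeric catalyst would be used.

## Route

Step 1
Reactants: 1 (2E,6E)-farnesol
Product: 2 (2E,6E)-farnesyl acetate
Conditions: Ac2O, pyridine, DMAP (cat.), CH2Cl2, 0 °C to rt
Reagents that add atoms: acetic anhydride, CC(=O)OC(C)=O
Why: Acylation of a primary allylic alcohol; the ester later serves as the electron-withdrawing group that deactivates the C7=C8 olefin towards electrophilic oxidants.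

Step 2
Reactants: 2 (2E,6E)-farnesyl acetate
Product: 3 (2E,6E)-10-bromo-11-hydroxy-3,7,11-trimethyldodeca-2,6-dien-1-yl acetate (racemic)
Conditions: NBS (1.1 equiv), THF/H2O, 0 °C
Reagents that add atoms: N-bromosuccinimide, O=C1CCC(=O)N1Br; water, O
Why: Terminal-selective bromohydrin formation of a polyprenyl chain in aqueous solvent, where the folded chain exposes the terminal olefin and the acetate deactivates the proximal one; water opens the bromonium ion at the tertiary carbon.

Step 3
Reactants: 3 bromohydrin acetate
Product: 4 (2E,6E)-10,11-epoxy-3,7,11-trimethyldodeca-2,6-dien-1-yl acetate (racemic)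
Conditions: DBU (1.5 equiv), CH2Cl2, rt
Reagents that add atoms: none
Why: Intramolecular Williamson closure of the bromohydrin; an amidine base in an aprotic solvent is used in place of carbonate in methanol so that the acetate is not methanolysed.

Step 4
Reactants: 4 terminal epoxide
Product: 5 (2E,6E)-3,7-dimethyl-10-oxodeca-2,6-dien-1-yl acetate
Conditions: HIO4·2H2O (1.2 equiv), THF/Et2O, 0 °C
Reagents that add atoms: none
Why: Periodic acid hydrates the epoxide and cleaves the glycol in one operation, removing the isopropylidene carbon; the aldehyde carbon is the future C1 and keeps the former epoxide oxygen, while the trisubstituted olefins and the acetate are untouched.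

Step 5
Reactants: 5 aldehyde
Product: 6 (2E,6E)-10,10-dimethoxy-3,7-dimethyldeca-2,6-dien-1-yl acetate
Conditions: HC(OMe)3 (3 equiv), PPTS (5 mol%), MeOH, rt
Reagents that add atoms: trimethyl orthoformate, COC(OC)OC
Why: Acid-catalysed acetalisation with the orthoester as water scavenger; the acetal shields the future C1 aldehyde from peroxymonosulfate, base and zirconium hydride in steps 6 to 10.

Step 6
Reactants: 6 dimethyl acetal
Product: 7 (2E,6S,7S)-6,7-epoxy-10,10-dimethoxy-3,7-dimethyldec-2-en-1-yl acetate
Conditions: L-fructose-derived bis-acetonide ketone (1,2:4,5-di-O-isopropylidene-β-L-erythro-2,3-hexodiulo-2,6-pyranose, 0.3 equiv), KHSO5 (as 2KHSO5·KHSO4·K2SO4, 1.4 equiv), K2CO3, Bu4NHSO4 (cat.), MeCN/CH2(OMe)2/aq. Na2B4O7 buffer (pH 10.5), 0 °C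
Reagents that add atoms: potassium peroxymonosulfate, [K+].[O-]S(=O)(=O)OO
Why: Shi epoxidation through a chiral dioxirane and a spiro transition state; the allylic acetate makes C7=C8 electron-poor, so only C11=C12 reacts. The L-fructose-derived ketone should deliver oxygen to the face that gives the S,S epoxide, which fixes C11 and the centre at C12 that is later inverted.

Step 7
Reactants: 7 epoxy acetate
Product: 8 (2E,6S,7S)-6,7-epoxy-10,10-dimethoxy-3,7-dimethyldec-2-en-1-ol
Conditions: K2CO3 (0.2 equiv), MeOH, 0 °C
Reagents that add atoms: none
Why: Base-catalysed transesterification; the trisubstituted epoxide and the acetal are inert to methoxide at 0 °C.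

Step 8
Reactants: 8 epoxy allylic alcohol
Product: 10 (2E,6S,7S)-1-bromo-6,7-epoxy-10,10-dimethoxy-3,7-dimethyldec-2-ene, via allylic mesylate 9 (not isolated)
Conditions: MsCl, Et3N, THF, −45 °C; then LiBr (4 equiv), THF, 0 °C
Reagents that add atoms: lithium bromide, [Li+].[Br-]; methanesulfonyl chloride, CS(=O)(=O)Cl (its atoms are present in 9 only)
Why: Sulfonylation and SN2 displacement by bromide below 0 °C give the primary allylic bromide without allylic transposition or loss of E geometry; the allylic mesylate reacts far faster with bromide than the epoxide does.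

Step 9
Reactants: 10 epoxy allylic bromide; 11 propyne
Product: 12 (5E,9S,10S)-9,10-epoxy-13,13-dimethoxy-6,10-dimethyltridec-5-en-2-yne
Conditions: 11 (excess), CuI (0.2 equiv), Bu4NI (0.2 equiv), K2CO3 (2 equiv), DMF, 0 °C to rt, sealed flask
Reagents that add atoms: none
Why: Copper-catalysed coupling of a terminal alkyne with a primary allylic halide forms C5–C6; attack at the primary carbon is preferred because the SN2′ mode would create a quaternary centre, and the carbonate base leaves epoxide and acetal alone.

Step 10
Reactants: 12 skipped enyne
Product: 14 (2E,5E,9S,10S)-9,10-epoxy-2-iodo-13,13-dimethoxy-6,10-dimethyltrideca-2,5-diene, via alkenylzirconocene chloride 13 (not isolated)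
Conditions: Cp2Zr(H)Cl (1.6 equiv), THF, rt then 40 °C; I2, THF, −20 °C; aq. Na2S2O3/NaHCO3
Reagents that add atoms: iodine, II; zirconocene chloride hydride, [H][Zr](Cl)(C1C=CC=C1)C1C=CC=C1 (its zirconium is present in 13 only)
Why: Hydrozirconation adds H and Zr syn across the alkyne much faster than to the trisubstituted olefin, and a slight excess of hydride equilibrates the regioisomers so that zirconium rests on the less hindered, methyl-bearing C4. Iodinolysis with retention gives the E-2-iodoalkene with C18 cis to C6, the geometry of the target's C4=C5 olefin.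

Step 11
Reactants: 14 alkenyl iodide acetal
Product: 15 (4S,5S,8E,11E)-4,5-epoxy-12-iodo-4,8-dimethyltrideca-8,11-dienal
Conditions: PPTS (0.2 equiv), acetone/H2O (9:1), 40 °C
Reagents that add atoms: water, O
Why: Mild acid-catalysed hydrolysis of an aliphatic dimethyl acetal; the pyridinium salt is weak enough that the trisubstituted epoxide is expected to survive.

Step 12
Reactants: 15 epoxy aldehyde; 16 (triphenylphosphoranylidene)acetaldehyde
Product: 17 (2E,6S,7S,10E,13E)-6,7-epoxy-14-iodo-6,10-dimethylpentadeca-2,10,13-trienal
Conditions: toluene, 80 °C
Reagents that add atoms: none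
Why: Wittig reaction with a stabilised formyl ylide gives the E-enal directly and adds C2 and C3; the conjugated product is less electrophilic than the saturated aldehyde, which limits a second homologation.

Step 13
Reactants: 17 enal; 18 dimethyl malonate
Product: 19 dimethyl 2-[(3R,6S,7S,10E,13E)-6,7-epoxy-14-iodo-6,10-dimethyl-1-oxopentadeca-10,13-dien-3-yl]malonate
Conditions: (S)-2-[bis(3,5-bis(trifluoromethyl)phenyl)(trimethylsilyloxy)methyl]pyrrolidine (10 mol%), PhCO2H (10 mol%), 18 (3 equiv), EtOH, 0 °C to rt
Reagents that add atoms: none
Why: Iminium-catalysed Michael addition of a malonate to an enal; in the E, s-trans iminium ion the diarylsilyloxymethyl group shields one face, so the malonate adds to C1 from the other, which with the (S)-catalyst should give 1R whatever the remote epoxide does. The step forms C1–C15 and frees the C3 aldehyde; basic conditions are avoided afterwards because the adduct can undergo retro-Michael cleavage.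

Step 14
Reactants: 19 iodo aldehyde malonate
Product: 20 dimethyl 2-[(1R,4E,7E,11S,12S)-11,12-epoxy-3-hydroxy-4,8,12-trimethylcyclotetradeca-4,7-dien-1-yl]malonate (mixture of C3 epimers)
Conditions: CrCl2 (10 equiv), NiCl2 (0.1 equiv), DMSO, rt, slow addition to 0.003 M
Reagents that add atoms: none
Why: Nozaki–Hiyama–Kishi reaction: zerovalent nickel inserts into the C4–I bond, transmetalation gives an alkenyl species of trivalent chromium, and this adds chemoselectively to the aldehyde to close the fourteen-membered ring at C3–C4 with retention of olefin geometry. Esters, the epoxide and the malonate C–H are tolerated; no facial control at C3 is claimed, and both epimers are carried on.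

Step 15
Reactants: 20 macrocyclic allylic alcohol
Product: 21 dimethyl 2-[(1R,4E,7E,11S,12S)-11,12-epoxy-4,8,12-trimethyl-3-oxocyclotetradeca-4,7-dien-1-yl]malonate
Conditions: Dess–Martin periodinane (1.5 equiv), NaHCO3, CH2Cl2, 0 °C to rt
Reagents that add atoms: none
Why: Dess–Martin oxidation converges both C3 epimers on one enone under buffered, non-basic conditions, so neither the epoxide nor the β-malonyl ketone (retro-Michael) is put at risk.

Step 16
Reactants: 21 macrocyclic enone
Product: 22 dimethyl 2-[(1R,3S,4E,7E,11S,12S)-11,12-epoxy-3-hydroxy-4,8,12-trimethylcyclotetradeca-4,7-dien-1-yl]malonate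
Conditions: (R)-2-methyl-CBS-oxazaborolidine (0.5 equiv), catecholborane (2 equiv), toluene/CH2Cl2, −78 °C
Reagents that add atoms: none
Why: Corey–Bakshi–Shibata reduction: the ketone binds the catalyst boron anti to its larger flank, here the α-methylalkenyl group at C4, and hydride is delivered within the complex, so the (R)-catalyst should give the 3S carbinol. 1,2-Reduction is favoured, and esters, epoxide and olefins are inert to catecholborane at −78 °C.

Step 17
Reactants: 22 (3S)-allylic alcohol
Product: 23 dimethyl 2-[(1R,3S,4E,7E,11S,12S)-3-(tert-butyldimethylsilyloxy)-11,12-epoxy-4,8,12-trimethylcyclotetradeca-4,7-dien-1-yl]malonate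
Conditions: TBSCl (2 equiv), imidazole (4 equiv), DMAP (cat.), DMF, rt
Reagents that add atoms: tert-butyldimethylsilyl chloride, CC(C)(C)[Si](C)(C)Cl
Why: Silylation of the secondary allylic alcohol without a Lewis-acidic silyl triflate that could activate the epoxide; it removes the hydroxyl that could lactonise onto a malonate ester or later attack the epoxide.

Step 18
Reactants: 23 silyl ether malonate
Product: 24 2-[(1R,3S,4E,7E,11S,12S)-3-(tert-butyldimethylsilyloxy)-11,12-epoxy-4,8,12-trimethylcyclotetradeca-4,7-dien-1-yl]malonic acid
Conditions: KOH (6 equiv), MeOH/THF/H2O, 50 °C; then aq. KHSO4 to pH 4, 0 °C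
Reagents that add atoms: potassium hydroxide, [K+].[OH-]
Why: Saponification of both esters; the silyl ether and the trisubstituted epoxide resist hydroxide, and cold, brief acidification limits contact of the epoxide with the free malonic acid, which is used at once.

Step 19
Reactants: 24 malonic acid; 25 formaldehyde
Product: 27 2-[(1R,3S,4E,7E,11S,12S)-3-(tert-butyldimethylsilyloxy)-11,12-epoxy-4,8,12-trimethylcyclotetradeca-4,7-dien-1-yl]prop-2-enoic acid, via Mannich base 26 (not isolated)
Conditions: Et2NH (2 equiv), 25 (37% aq., 5 equiv), EtOAc, 0 °C then 65 °C; NaH2PO4 buffer (pH 5) work-up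
Reagents that add atoms: diethylamine, CCNCC (its atoms are present in 26 only)
Why: Mannich condensation at C15 followed by decarboxylative loss of the amine, the classical route to 2-substituted acrylic acids, installs the C15=C17 methylene and leaves C16 as the free acid. The medium is an amine-buffered carboxylate in which the epoxide is not activated.

Step 20
Reactants: 27 macrocyclic (11S,12S)-epoxy acrylic acid
Product: 28 11-deacetyl-3-O-(tert-butyldimethylsilyl) derivative of the target
Conditions: CSA (0.1 equiv), CH2Cl2, 0 °C to rt
Reagents that add atoms: none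
Why: The sulfonic acid protonates the epoxide oxygen, the C12–O bond lengthens because C12 is tertiary, and a carboxyl oxygen of C16 attacks C12 anti to the departing oxygen; proton loss gives the lactone and the free C11 hydroxyl. The closest known reaction type is the acid-catalysed lactonisation of epoxy carboxylic acids, which opens trisubstituted epoxides at the more substituted carbon with inversion and is routine for five- and six-membered lactones. The only ring closed is the seven-membered lactone (O, C12, C13, C14, C1, C15, C16), in a 7-exo-tet mode; the competing 8-endo attack at secondary C11 is disfavoured by ring size and by the smaller positive charge at C11. The new stereocentre C12 is controlled by the epoxide made in step 6: backside attack turns 12S into 12R, and C11 keeps its S configuration. The step needs regioselectivity for C12, stereospecific opening without a free cation, and chemoselectivity over transannular reactions. A catalytic weak acid, a non-nucleophilic solvent of low polarity and low temperature keep the C12–O bond from ionising fully, and the nucleophile is already held in the ring, where the macrocycle can reach a product-like conformation with the carboxyl anti to the epoxide oxygen. O3 is silylated so that it cannot compete as a nucleophile.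

Step 21
Reactants: 28 hydroxy lactone
Product: 29 3-O-(tert-butyldimethylsilyl) derivative of the target
Conditions: Ac2O (3 equiv), pyridine, DMAP (0.1 equiv), CH2Cl2, 0 °C to rt
Reagents that add atoms: acetic anhydride, CC(=O)OC(C)=O
Why: Acylation of the only free hydroxyl, the secondary C11 alcohol; mild amine bases are compatible with the exo-methylene lactone at this temperature.

Step 22
Reactants: 29 silyl ether acetate
Product: 30 target
Conditions: HF·pyridine, pyridine, THF, 0 °C to rt
Reagents that add atoms: none
Why: Buffered fluoride cleaves the secondary allylic silyl ether without base, so the exo-methylene lactone and the acetate are left intact and no stereocentre is touched.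

## Compound list

1 | (2E,6E)-farnesol | CC(C)=CCC/C(C)=C/CC/C(C)=C/CO | starting material
2 | (2E,6E)-farnesyl acetate | CC(C)=CCC/C(C)=C/CC/C(C)=C/COC(C)=O | intermediate
3 | (2E,6E)-10-bromo-11-hydroxy-3,7,11-trimethyldodeca-2,6-dien-1-yl acetate (racemic) | CC(C)(O)C(Br)CC/C(C)=C/CC/C(C)=C/COC(C)=O | intermediate
4 | (2E,6E)-10,11-epoxy-3,7,11-trimethyldodeca-2,6-dien-1-yl acetate (racemic) | CC1(C)OC1CC/C(C)=C/CC/C(C)=C/COC(C)=O | intermediate
5 | (2E,6E)-3,7-dimethyl-10-oxodeca-2,6-dien-1-yl acetate | O=CCC/C(C)=C/CC/C(C)=C/COC(C)=O | intermediate
6 | (2E,6E)-10,10-dimethoxy-3,7-dimethyldeca-2,6-dien-1-yl acetate | COC(OC)CC/C(C)=C/CC/C(C)=C/COC(C)=O | intermediate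
7 | (2E,6S,7S)-6,7-epoxy-10,10-dimethoxy-3,7-dimethyldec-2-en-1-yl acetate | COC(OC)CC[C@]1(C)O[C@H]1CC/C(C)=C/COC(C)=O | intermediate
8 | (2E,6S,7S)-6,7-epoxy-10,10-dimethoxy-3,7-dimethyldec-2-en-1-ol | COC(OC)CC[C@]1(C)O[C@H]1CC/C(C)=C/CO | intermediate
9 | (2E,6S,7S)-6,7-epoxy-10,10-dimethoxy-3,7-dimethyldec-2-en-1-yl methanesulfonate (not isolated) | COC(OC)CC[C@]1(C)O[C@H]1CC/C(C)=C/COS(C)(=O)=O | intermediate
10 | (2E,6S,7S)-1-bromo-6,7-epoxy-10,10-dimethoxy-3,7-dimethyldec-2-ene | COC(OC)CC[C@]1(C)O[C@H]1CC/C(C)=C/CBr | intermediate
11 | propyne | CC#C | starting material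
12 | (5E,9S,10S)-9,10-epoxy-13,13-dimethoxy-6,10-dimethyltridec-5-en-2-yne | COC(OC)CC[C@]1(C)O[C@H]1CC/C(C)=C/CC#CC | intermediate
13 | alkenylzirconocene chloride from 12, zirconium on C4 and trans to C6 (not isolated; cyclopentadienyl rings drawn carbon-bound) | COC(OC)CC[C@]1(C)O[C@H]1CC/C(C)=C/C/C=C(\C)[Zr](Cl)(C2C=CC=C2)C2C=CC=C2 | intermediate
14 | (2E,5E,9S,10S)-9,10-epoxy-2-iodo-13,13-dimethoxy-6,10-dimethyltrideca-2,5-diene | COC(OC)CC[C@]1(C)O[C@H]1CC/C(C)=C/C/C=C(\C)I | intermediate
15 | (4S,5S,8E,11E)-4,5-epoxy-12-iodo-4,8-dimethyltrideca-8,11-dienal | O=CCC[C@]1(C)O[C@H]1CC/C(C)=C/C/C=C(\C)I | intermediate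
16 | (triphenylphosphoranylidene)acetaldehyde | O=CC=P(c1ccccc1)(c1ccccc1)c1ccccc1 | starting material
17 | (2E,6S,7S,10E,13E)-6,7-epoxy-14-iodo-6,10-dimethylpentadeca-2,10,13-trienal | O=C/C=C/CC[C@]1(C)O[C@H]1CC/C(C)=C/C/C=C(\C)I | intermediate
18 | dimethyl malonate | COC(=O)CC(=O)OC | starting material
19 | dimethyl 2-[(3R,6S,7S,10E,13E)-6,7-epoxy-14-iodo-6,10-dimethyl-1-oxopentadeca-10,13-dien-3-yl]malonate | O=CC[C@H](C(C(=O)OC)C(=O)OC)CC[C@]1(C)O[C@H]1CC/C(C)=C/C/C=C(\C)I | intermediate
20 | dimethyl 2-[(1R,4E,7E,11S,12S)-11,12-epoxy-3-hydroxy-4,8,12-trimethylcyclotetradeca-4,7-dien-1-yl]malonate (C3 epimers) | OC1C[C@H](C(C(=O)OC)C(=O)OC)CC[C@]2(C)O[C@H]2CC/C(C)=C/C/C=C1\C | intermediate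
21 | dimethyl 2-[(1R,4E,7E,11S,12S)-11,12-epoxy-4,8,12-trimethyl-3-oxocyclotetradeca-4,7-dien-1-yl]malonate | O=C1C[C@H](C(C(=O)OC)C(=O)OC)CC[C@]2(C)O[C@H]2CC/C(C)=C/C/C=C1\C | intermediate
22 | dimethyl 2-[(1R,3S,4E,7E,11S,12S)-11,12-epoxy-3-hydroxy-4,8,12-trimethylcyclotetradeca-4,7-dien-1-yl]malonate | O[C@H]1C[C@H](C(C(=O)OC)C(=O)OC)CC[C@]2(C)O[C@H]2CC/C(C)=C/C/C=C1\C | intermediate
23 | dimethyl 2-[(1R,3S,4E,7E,11S,12S)-3-(tert-butyldimethylsilyloxy)-11,12-epoxy-4,8,12-trimethylcyclotetradeca-4,7-dien-1-yl]malonate | CC(C)(C)[Si](C)(C)O[C@H]1C[C@H](C(C(=O)OC)C(=O)OC)CC[C@]2(C)O[C@H]2CC/C(C)=C/C/C=C1\C | intermediate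
24 | 2-[(1R,3S,4E,7E,11S,12S)-3-(tert-butyldimethylsilyloxy)-11,12-epoxy-4,8,12-trimethylcyclotetradeca-4,7-dien-1-yl]malonic acid | CC(C)(C)[Si](C)(C)O[C@H]1C[C@H](C(C(=O)O)C(=O)O)CC[C@]2(C)O[C@H]2CC/C(C)=C/C/C=C1\C | intermediate
25 | formaldehyde | C=O | starting material
26 | Mannich base: 24 carrying a diethylaminomethyl group on C15 (not isolated) | CC(C)(C)[Si](C)(C)O[C@H]1C[C@H](C(CN(CC)CC)(C(=O)O)C(=O)O)CC[C@]2(C)O[C@H]2CC/C(C)=C/C/C=C1\C | intermediate
27 | 2-[(1R,3S,4E,7E,11S,12S)-3-(tert-butyldimethylsilyloxy)-11,12-epoxy-4,8,12-trimethylcyclotetradeca-4,7-dien-1-yl]prop-2-enoic acid | CC(C)(C)[Si](C)(C)O[C@H]1C[C@H](C(=C)C(=O)O)CC[C@]2(C)O[C@H]2CC/C(C)=C/C/C=C1\C | intermediate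
28 | 11-deacetyl-3-O-(tert-butyldimethylsilyl) derivative of the target (1R,3S,11S,12R) | C=C1C(=O)O[C@]2(C)CC[C@@H]1C[C@H](O[Si](C)(C)C(C)(C)C)/C(C)=C/C/C=C(\C)CC[C@@H]2O | intermediate
29 | 3-O-(tert-butyldimethylsilyl) derivative of the target | C=C1C(=O)O[C@]2(C)CC[C@@H]1C[C@H](O[Si](C)(C)C(C)(C)C)/C(C)=C/C/C=C(\C)CC[C@@H]2OC(C)=O | intermediate
30 | target | C=C1C(=O)O[C@]2(C)CC[C@@H]1C[C@H](O)/C(C)=C/C/C=C(\C)CC[C@@H]2OC(C)=O | target

## Step count and least certain steps

Total: 22 steps. Longest linear sequence: 22 steps, from 1 (the route is fully linear; 11, 16, 18 and 25 are bought).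

**Step 20 (key step).**
- What may go wrong: full ionisation at C12 before the carboxyl arrives would lead to elimination, hydride shift or transannular capture by the C7=C8 olefin; attack at C11 is the other leak. The seven-membered closure has few close precedents.
- Fallback, from 27 back to 29: the epoxide is hydrolysed with dilute aqueous acid (HClO4 cat., THF/H2O, 0 °C), where water in large excess opens C12 with inversion to give the (11S,12R)-diol acid F1. The secondary C11 hydroxyl is acetylated selectively (Ac2O, pyridine, 0 °C) to give the 11-acetoxy-12-hydroxy acid F2. Yamaguchi lactonisation (2,4,6-trichlorobenzoyl chloride, Et3N, then DMAP, toluene, 80 °C) onto the tertiary hydroxyl, with retention at C12, gives 29.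

**Step 10 (hydrozirconation–iodination).**
- What may go wrong: reductive opening of the epoxide by the zirconium hydride during the equilibration that regiocontrol needs, or incomplete placement of the metal on C4.
- Fallback, from 12 back to 14: palladium-catalysed syn hydrostannation (Bu3SnH, PdCl2(PPh3)2, THF, 0 °C), which is inert to epoxides, gives the C4 alkenylstannane F3 after separation from its regioisomer. Iododestannylation (I2, CH2Cl2, 0 °C) with retention gives 14.

**Step 14 (ring closure).**
- What may go wrong: oligomerisation competing with cyclisation, slow insertion into the hindered trisubstituted iodide, and protonation of the alkenylchromium in place of addition.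
- Fallback, from 12 back to 20, a nickel-catalysed reductive alkyne–aldehyde macrocyclisation that needs no iodide: acetal 12 is hydrolysed as in step 11 to the ynal F4 and homologated with 16 to the enynal F5. Malonate 18 is added as in step 13 to give the alkynyl aldehyde malonate F6. Ni(cod)2 with the carbene ligand IMes and Et3SiH (THF, slow addition) joins C3 to the methyl-bearing alkyne carbon with syn delivery of hydrogen to C5, giving the macrocyclic triethylsilyl ether F7. HF·pyridine releases 20.

**Step 16 (reduction at C3).**
- What may go wrong: the conformation of the macrocyclic enone overriding the catalyst's facial preference, or competing conjugate reduction.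
- Fallback, from 20 back to 22: the C3 epimers of 20 are separated. The 3S epimer is 22. The 3R epimer F8 is inverted by a Mitsunobu reaction (chloroacetic acid, PPh3, DIAD, THF, 0 °C) to the (3S)-chloroacetate F9, which thiourea and NaHCO3 in EtOH cleave under near-neutral conditions to 22.

**Steps 18–19 (malonic acid and methylenation).**
- What may go wrong: protonation of the epoxide by the free malonic acid during acidification or heating, which would open it early and with less control.
- Fallback, from 23 back to 27, never passing through a free diacid: mono-saponification (KOH 1.05 equiv, MeOH, 0 °C) gives the half ester F10, handled as its potassium salt. Mannich methylenation on that salt (Et2NH·HCl, aqueous 25, THF, 60 °C) gives the methyl acrylate F11. Neutral hydrolysis with Me3SnOH (1,2-dichloroethane, 70 °C) gives 27.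

## Further compounds

F1 | step 20 | 2-[(1R,3S,4E,7E,11S,12R)-3-(tert-butyldimethylsilyloxy)-11,12-dihydroxy-4,8,12-trimethylcyclotetradeca-4,7-dien-1-yl]prop-2-enoic acid | CC(C)(C)[Si](C)(C)O[C@H]1C[C@H](C(=C)C(=O)O)CC[C@@](C)(O)[C@@H](O)CC/C(C)=C/C/C=C1\C
F2 | step 20 | 2-[(1R,3S,4E,7E,11S,12R)-11-acetoxy-3-(tert-butyldimethylsilyloxy)-12-hydroxy-4,8,12-trimethylcyclotetradeca-4,7-dien-1-yl]prop-2-enoic acid | CC(C)(C)[Si](C)(C)O[C@H]1C[C@H](C(=C)C(=O)O)CC[C@@](C)(O)[C@@H](OC(C)=O)CC/C(C)=C/C/C=C1\C
F3 | step 10 | (2E,5E,9S,10S)-9,10-epoxy-13,13-dimethoxy-6,10-dimethyl-2-(tributylstannyl)trideca-2,5-diene | COC(OC)CC[C@]1(C)O[C@H]1CC/C(C)=C/C/C=C(\C)[Sn](CCCC)(CCCC)CCCC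
F4 | step 14 | (4S,5S,8E)-4,5-epoxy-4,8-dimethyltridec-8-en-11-ynal | O=CCC[C@]1(C)O[C@H]1CC/C(C)=C/CC#CC
F5 | step 14 | (2E,6S,7S,10E)-6,7-epoxy-6,10-dimethylpentadeca-2,10-dien-13-ynal | O=C/C=C/CC[C@]1(C)O[C@H]1CC/C(C)=C/CC#CC
F6 | step 14 | dimethyl 2-[(3R,6S,7S,10E)-6,7-epoxy-6,10-dimethyl-1-oxopentadec-10-en-13-yn-3-yl]malonate | O=CC[C@H](C(C(=O)OC)C(=O)OC)CC[C@]1(C)O[C@H]1CC/C(C)=C/CC#CC
F7 | step 14 | dimethyl 2-[(1R,4E,7E,11S,12S)-11,12-epoxy-4,8,12-trimethyl-3-(triethylsilyloxy)cyclotetradeca-4,7-dien-1-yl]malonate (C3 epimers) | CC[Si](CC)(CC)OC1C[C@H](C(C(=O)OC)C(=O)OC)CC[C@]2(C)O[C@H]2CC/C(C)=C/C/C=C1\C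
F8 | step 16 | dimethyl 2-[(1R,3R,4E,7E,11S,12S)-11,12-epoxy-3-hydroxy-4,8,12-trimethylcyclotetradeca-4,7-dien-1-yl]malonate | O[C@@H]1C[C@H](C(C(=O)OC)C(=O)OC)CC[C@]2(C)O[C@H]2CC/C(C)=C/C/C=C1\C
F9 | step 16 | dimethyl 2-[(1R,3S,4E,7E,11S,12S)-3-(chloroacetoxy)-11,12-epoxy-4,8,12-trimethylcyclotetradeca-4,7-dien-1-yl]malonate | O=C(CCl)O[C@H]1C[C@H](C(C(=O)OC)C(=O)OC)CC[C@]2(C)O[C@H]2CC/C(C)=C/C/C=C1\C
F10 | step 19 | 2-[(1R,3S,4E,7E,11S,12S)-3-(tert-butyldimethylsilyloxy)-11,12-epoxy-4,8,12-trimethylcyclotetradeca-4,7-dien-1-yl]malonic acid monomethyl ester (mixture at C15) | CC(C)(C)[Si](C)(C)O[C@H]1C[C@H](C(C(=O)O)C(=O)OC)CC[C@]2(C)O[C@H]2CC/C(C)=C/C/C=C1\C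
F11 | step 19 | methyl 2-[(1R,3S,4E,7E,11S,12S)-3-(tert-butyldimethylsilyloxy)-11,12-epoxy-4,8,12-trimethylcyclotetradeca-4,7-dien-1-yl]prop-2-enoate | CC(C)(C)[Si](C)(C)O[C@H]1C[C@H](C(=C)C(=O)OC)CC[C@]2(C)O[C@H]2CC/C(C)=C/C/C=C1\C
A1 | alternative 1 | open-chain diyne with the lactone, 11-acetate and 3-O-triethylsilyl ether in place; methyl-capped alkynes at C3 and C6 | C=C1C(=O)O[C@](C)(CC[C@@H]1C[C@H](O[Si](CC)(CC)CC)C#CC)[C@@H](OC(C)=O)CC/C(C)=C/CC#CC
A2 | alternative 1 | fourteen-membered cycloalkyne lactone lacking C18 (3-O-triethylsilyl, 11-O-acetyl) | C=C1C(=O)O[C@]2(C)CC[C@@H]1C[C@H](O[Si](CC)(CC)CC)C#CC/C=C(\C)CC[C@@H]2OC(C)=O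
A3 | alternative 2 | dioxinone alcohol: 2,2-dimethyl-1,3-dioxin-4-one on C3, α,β-unsaturated seven-membered lactone with hydroxymethyl C17 on C15 | CC1(C)OC(/C(C)=C/C/C=C(\C)CC[C@H](OC(C)=O)[C@@]2(C)CCC=C(CO)C(=O)O2)=CC(=O)O1
A4 | alternative 2 | 3-oxo analogue of the target | C=C1C(=O)O[C@]2(C)CC[C@@H]1CC(=O)/C(C)=C/C/C=C(\C)CC[C@@H]2OC(C)=O
A5 | alternative 3 | open-chain C5 tributylstannyl alkene and C6 allylic chloride with the lactone, 11-acetate and 3-O-silyl ether in place | C=C1C(=O)O[C@](C)(CC[C@@H]1C[C@H](O[Si](C)(C)C(C)(C)C)/C(C)=C/[Sn](CCCC)(CCCC)CCCC)[C@@H](OC(C)=O)CC/C(C)=C/CCl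
A6 | alternative 3 | 3-O-(tert-butyldimethylsilyl) derivative of the target (identical with 29) | C=C1C(=O)O[C@]2(C)CC[C@@H]1C[C@H](O[Si](C)(C)C(C)(C)C)/C(C)=C/C/C=C(\C)CC[C@@H]2OC(C)=O
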